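**Strategy.** The pendant aryl ring on C1 (ring C) and the dimethoxybenzo ring A are the same 3,4-dimethoxyphenyl unit, and C2 and C3 carry trans methyl groups. Disconnecting C4–C4a therefore unveils 4,4-bis(3,4-dimethoxyphenyl)-2,3-dimethylbutanoic acid: C1 is a non-stereogenic diaryl methine, and the C1–C4 chain is the twofold-symmetric (2S,3S)-2,3-dimethylsuccinic acid, one carboxyl of which has taken up two aryl Grignard units. An intramolecular Friedel–Crafts acylation closes ring B and, by choosing one of the two diastereotopic aryl rings, sets the C1 stereocenter under control of the two methyl-bearing centers. Hydrogenolysis of the ketone completes galbulin.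

Key step: step 6

Remark: atom numbers refer to the target as a 1-aryltetralin (C1 bears ring C, C2 and C3 the methyl groups, C4 is the CH2 group, C4a and C8a belong to ring A, the six-membered carbocycle is ring B). LiN(i-Pr)2 and (3,4-dimethoxyphenyl)magnesium bromide are used as purchased THF solutions.

Step 1
Reactants: 1 (R)-4-benzyl-3-propanoyl-1,3-oxazolidin-2-one (2 equiv per product)
Product: 3 (2S,3S)-1,4-bis[(4R)-4-benzyl-2-oxo-1,3-oxazolidin-3-yl]-2,3-dimethylbutane-1,4-dione, via lithium Z-enolate 2 (not isolated)
Conditions: LiN(i-Pr)2, THF, −78 °C; then TiCl4, −78 °C → rt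
Reagents that add atoms: none
Why: Oxidative enolate homocoupling: the chelated Z-enolate is oxidized by TiCl4 (tetravalent titanium goes to trivalent titanium) and two units join at their α-carbons, each on the face opposite the benzyl group of its auxiliary, which should set both new centers S and make the twofold-symmetric dimer the main diastereomer.

Step 2
Reactants: 3 bis-imide
Product: 5 (2S,3S)-2,3-dimethylbutanedioic acid, via diperoxy acid 4 (not isolated)
Conditions: LiOH, 30% H2O2, THF/H2O, 0 °C; then aq. Na2SO3; then HCl to pH 1
Reagents that add atoms: hydrogen peroxide (acting as LiOOH), OO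
Why: Auxiliary hydrolysis with LiOOH: the hydroperoxide attacks the exocyclic imide carbonyl selectively, sulfite reduces the peracid, and the cold, weakly basic medium should leave both α-stereocenters untouched while the auxiliary is recovered.

Step 3
Reactants: 5 (2S,3S)-2,3-dimethylbutanedioic acid
Product: 7 (3S,4S)-3,4-dimethyloxolane-2,5-dione (trans anhydride), via mixed acetic anhydride 6 (not isolated)
Conditions: AcCl (neat), 50 °C; evaporate
Reagents that add atoms: none
Why: Cyclodehydration of a 1,4-diacid through its mixed acetic anhydride gives the five-membered anhydride without base; the temperature is kept low because the trans anhydride can isomerize to the cis (meso) form on strong heating.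

Step 4
Reactants: 7 (3S,4S)-3,4-dimethyloxolane-2,5-dione; 8 (3,4-dimethoxyphenyl)magnesium bromide (2.5 equiv)
Product: 11 (3S,4S)-5,5-bis(3,4-dimethoxyphenyl)-3,4-dimethyloxolan-2-one, via bromomagnesium keto carboxylate 9 (not isolated), via hydroxy acid 10 (not isolated)
Conditions: LaCl3·2LiCl (0.3 equiv), THF, −78 → 0 °C; then 1 M HCl, 0 °C → rt
Reagents that add atoms: (3,4-dimethoxyphenyl)magnesium bromide, COc1ccc([Mg]Br)cc1OC
Why: Grignard addition to a cyclic anhydride: the first aryl opens the ring to a keto carboxylate whose carboxylate is inert, the second adds to the ketone (LaCl3·2LiCl favors addition over enolization), and the tertiary γ-hydroxy acid lactonizes on acidification; the two carbonyls of 7 are homotopic, so no regiochemistry arises, and no new stereocenter forms.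

Step 5
Reactants: 11 diaryl lactone
Product: 12 (2S,3R)-4,4-bis(3,4-dimethoxyphenyl)-2,3-dimethylbutanoic acid
Conditions: H2 (5 bar), Pd(OH)2/C, AcOH/EtOAc, 50 °C
Reagents that add atoms: none
Why: Hydrogenolysis of the doubly benzylic C–O bond of the lactone on palladium frees the acid and turns C1 into a CH carrying two identical aryl rings without a free carbocation, so the adjacent methyl-bearing center should not be scrambled by elimination.

Step 6
Reactants: 12 (2S,3R)-4,4-bis(3,4-dimethoxyphenyl)-2,3-dimethylbutanoic acid
Product: 14 (2S,3R,4S)-4-(3,4-dimethoxyphenyl)-6,7-dimethoxy-2,3-dimethyl-3,4-dihydronaphthalen-1(2H)-one, via mixed trifluoroacetic anhydride 13 (not isolated)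
Conditions: (CF3CO)2O, CH2Cl2, 0 °C → rt
Reagents that add atoms: none
Why: Intramolecular Friedel–Crafts acylation: (CF3CO)2O turns the acid into mixed anhydride 13, whose acyl carbon (the future C4) is attacked by the ring carbon para to a methoxy group (the future C4a) of one aryl ring, and loss of a proton restores ring A. The closest known reaction type is the cyclization of 4,4-diarylbutanoic acids to 4-aryl-1-tetralones. Ring B closes as a six-membered ring in the 6-exo-trig mode at the acyl carbon. The only new stereocenter is the diaryl-bearing carbon (C1 of the target), which becomes stereogenic because the two aryl rings are diastereotopic; it is controlled by the two methyl-bearing centers, since in the chair-like transition state with both methyl groups equatorial the aryl ring left behind is equatorial (trans to the C2 methyl) for one choice and axial, gauche to both the C2 methyl and C3, for the other. The step needs selection between the two aryl rings, closure para and not ortho to a methoxy group, and retention of the α-methyl center; the trans-dimethyl backbone, the crowding of the position between ring substituents and the base-free acidic medium should secure these in turn. Should C3–H (α to the new ketone) enolize at all, it can only return to the more stable trans arrangement already present.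

Step 7
Reactants: 14 tetralone
Product: 16 galbulin, (1S,2S,3R)-1-(3,4-dimethoxyphenyl)-6,7-dimethoxy-2,3-dimethyl-1,2,3,4-tetrahydronaphthalene, via benzylic alcohol 15 (not isolated)
Conditions: H2 (5 bar), 10% Pd/C, AcOH, 60 °C
Reagents that add atoms: none
Why: Hydrogenolysis of an electron-rich aryl ketone to the methylene group on Pd/C in acetic acid (reduction to the benzylic alcohol, then C–O hydrogenolysis); no base is present, so the three stereocenters should be retained.

**Compound list**

1 | (R)-4-benzyl-3-propanoyl-1,3-oxazolidin-2-one | CCC(=O)N1[C@H](Cc2ccccc2)COC1=O | starting material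
2 | lithium Z-enolate of 1 | C/C=C(\[O-])N1[C@H](Cc2ccccc2)COC1=O.[Li+] | intermediate (not isolated)
3 | (2S,3S)-1,4-bis[(4R)-4-benzyl-2-oxo-1,3-oxazolidin-3-yl]-2,3-dimethylbutane-1,4-dione | O=C1OC[C@@H](Cc2ccccc2)N1C(=O)[C@@H](C)[C@H](C)C(=O)N1[C@H](Cc2ccccc2)COC1=O | intermediate
4 | (2S,3S)-2,3-dimethylbutanediperoxoic acid (dilithium salt in the flask) | OOC(=O)[C@@H](C)[C@H](C)C(=O)OO | intermediate (not isolated)
5 | (2S,3S)-2,3-dimethylbutanedioic acid | OC(=O)[C@@H](C)[C@H](C)C(=O)O | intermediate
6 | (2S,3S)-4-acetyloxy-2,3-dimethyl-4-oxobutanoic acid (mixed acetic anhydride) | CC(=O)OC(=O)[C@@H](C)[C@H](C)C(=O)O | intermediate (not isolated)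
7 | (3S,4S)-3,4-dimethyloxolane-2,5-dione | O=C1OC(=O)[C@@H](C)[C@@H]1C | intermediate
8 | (3,4-dimethoxyphenyl)magnesium bromide | COc1ccc([Mg]Br)cc1OC | starting material
9 | bromomagnesium (2S,3S)-4-(3,4-dimethoxyphenyl)-2,3-dimethyl-4-oxobutanoate | COc1ccc(C(=O)[C@@H](C)[C@H](C)C(=O)O[Mg]Br)cc1OC | intermediate (not isolated)
10 | (2S,3S)-4,4-bis(3,4-dimethoxyphenyl)-4-hydroxy-2,3-dimethylbutanoic acid | OC(=O)[C@@H](C)[C@H](C)C(O)(c1ccc(OC)c(OC)c1)c1ccc(OC)c(OC)c1 | intermediate (not isolated)
11 | (3S,4S)-5,5-bis(3,4-dimethoxyphenyl)-3,4-dimethyloxolan-2-one | O=C1OC(c2ccc(OC)c(OC)c2)(c2ccc(OC)c(OC)c2)[C@@H](C)[C@@H]1C | intermediate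
12 | (2S,3R)-4,4-bis(3,4-dimethoxyphenyl)-2,3-dimethylbutanoic acid | OC(=O)[C@@H](C)[C@H](C)C(c1ccc(OC)c(OC)c1)c1ccc(OC)c(OC)c1 | intermediate
13 | (2S,3R)-4,4-bis(3,4-dimethoxyphenyl)-2,3-dimethylbutanoic trifluoroacetic anhydride | O=C(OC(=O)C(F)(F)F)[C@@H](C)[C@H](C)C(c1ccc(OC)c(OC)c1)c1ccc(OC)c(OC)c1 | intermediate (not isolated)
14 | (2S,3R,4S)-4-(3,4-dimethoxyphenyl)-6,7-dimethoxy-2,3-dimethyl-3,4-dihydronaphthalen-1(2H)-one | COc1ccc([C@H]2c3cc(OC)c(OC)cc3C(=O)[C@@H](C)[C@@H]2C)cc1OC | intermediate
15 | (2S,3R,4S)-4-(3,4-dimethoxyphenyl)-6,7-dimethoxy-2,3-dimethyl-1,2,3,4-tetrahydronaphthalen-1-ol (C1 epimers) | COc1ccc([C@H]2c3cc(OC)c(OC)cc3C(O)[C@@H](C)[C@@H]2C)cc1OC | intermediate (not isolated)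
16 | galbulin, (1S,2S,3R)-1-(3,4-dimethoxyphenyl)-6,7-dimethoxy-2,3-dimethyl-1,2,3,4-tetrahydronaphthalene | COc1ccc([C@H]2c3cc(OC)c(OC)cc3C[C@@H](C)[C@@H]2C)cc1OC | target

Total step count: 7. Longest linear sequence: 7 steps (from 1).

**Steps most likely to fail**

Step 6. The ring closure may discriminate poorly between the two diastereotopic aryl rings, because the transition state with the remaining aryl ring axial may compete. The fallback sets out from 12 and comes back at 14. The ring is closed without regard to selectivity (P2O5/MeSO3H, rt), which should give 14 together with its C4 epimer, (2S,3R,4R)-4-(3,4-dimethoxyphenyl)-6,7-dimethoxy-2,3-dimethyl-3,4-dihydronaphthalen-1(2H)-one F1. The mixture is then equilibrated with KOt-Bu in t-BuOH/THF under argon. C4–H of a 4-aryl-1-tetralone is doubly benzylic and conjugated to the carbonyl through ring A (extended enolate), and C2–H is α to the ketone, whereas the C3 methyl center cannot epimerize. Thermodynamic control relayed from C3 should therefore collect the material in the all-trans, all-equatorial isomer 14.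

Step 1. The radical-type coupling may give the meso-type (2R,3S) dimer and reduced imide, with a low mass balance. The fallback sets out from 1 and comes back at 5. Enolate 2 is formed with LiN(i-Pr)2 and alkylated with purchased ethyl (S)-2-{[(trifluoromethyl)sulfonyl]oxy}propanoate. This is an SN2 displacement with inversion at the lactate carbon, with the auxiliary controlling the enolate face. It should give ethyl (2S,3S)-4-[(4R)-4-benzyl-2-oxo-1,3-oxazolidin-3-yl]-2,3-dimethyl-4-oxobutanoate F2. LiOH/H2O2 removes the auxiliary to give (2S,3S)-4-ethoxy-2,3-dimethyl-4-oxobutanoic acid F3, and saponification with LiOH gives 5.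

Step 4. The hindered, electron-rich aryl ketone in 9 may be enolized instead of attacked, so the reaction may stall at the keto acid and the methyl-bearing carbon next to the ketone may epimerize. The fallback sets out from 7 and comes back at 11. Methanol opens 7 (homotopic carbonyls) to (2S,3S)-4-methoxy-2,3-dimethyl-4-oxobutanoic acid F4. (3,4-Dimethoxyphenyl)lithium F5 is made from 4-bromo-1,2-dimethoxybenzene and n-BuLi in THF at −78 °C. Used in excess with CeCl3 at −78 °C, it deprotonates the acid and adds twice to the ester group. Acidification gives hydroxy acid 10, which lactonizes to 11.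

**Further compounds**

F1 | step 6 | (2S,3R,4R)-4-(3,4-dimethoxyphenyl)-6,7-dimethoxy-2,3-dimethyl-3,4-dihydronaphthalen-1(2H)-one | COc1ccc([C@@H]2c3cc(OC)c(OC)cc3C(=O)[C@@H](C)[C@@H]2C)cc1OC
F2 | step 1 | ethyl (2S,3S)-4-[(4R)-4-benzyl-2-oxo-1,3-oxazolidin-3-yl]-2,3-dimethyl-4-oxobutanoate | CCOC(=O)[C@@H](C)[C@H](C)C(=O)N1[C@H](Cc2ccccc2)COC1=O
F3 | step 1 | (2S,3S)-4-ethoxy-2,3-dimethyl-4-oxobutanoic acid | CCOC(=O)[C@@H](C)[C@H](C)C(=O)O
F4 | step 4 | (2S,3S)-4-methoxy-2,3-dimethyl-4-oxobutanoic acid | COC(=O)[C@@H](C)[C@H](C)C(=O)O
F5 | step 4 | (3,4-dimethoxyphenyl)lithium | [Li]c1ccc(OC)c(OC)c1
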